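**Plan**

1. Locants: decalin C1 (acyl), C2 (CH3), C3=C4, C4a (OH), C5, C6 (CO2H), C7, C8 (CH3), C8a; ring A = C4a-C5-C6-C7-C8-C8a, ring B = C1-C2-C3-C4-C4a-C8a; acyl carbon C9; imide carbons C2′–C5′.
2. Retrosynthetic cuts, in order: imide C3′=C4′ and C9–C3′ (selenoxide elimination, aldol of succinimide 26 onto aldehyde 19); C1–C8a of ring B (radical closure); C4–C4a (acetylide onto enone 5); then ring A back to a cyclobutanol (C7–C8 opened, C4a–C7 restored).
3. Forward: ring A is made first, by a two-carbon ring expansion of allenyl cyclobutanol 4 (four- to six-membered); the C1–C4 chain is added at C4a; ring B closes at C1–C8a; the imide is attached last.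
4. Enabling feature: in ring A the oxygen-bearing C4a and the carboxyl-bearing C6 are 1,3-related and C8 carries a methyl two carbons from C4a, so ring A is a 3-carboxy-cyclobutanol (C4a, C5, C6, C7) into which an allene (C8a, C8, the C8 methyl) is inserted when the strained C4a–C7 bond is cleaved; the enone that results is the handle for both later bonds, at C4a and at C8a.
5. Stereochemistry: C6 from the chiral rhodium catalyst (made first as the 6-epimer to steer C4a, corrected later by equilibration); C4a from acetylide attack anti to the C6 ester; C8a from the cis ring closure; C8 from hydrogen-atom transfer anti to C1; C1 by equilibration; C2 from (S)-but-3-yn-2-ol; the octenyl centre from an iridium allylic alkylation.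

Key step: step 3

Remark: names use the decalin locants of the plan; the sense of induction of the chiral ligand in step 3 is to be established on the first run; that of the ligand in step 14 is assumed, and the antipodal ligand is taken if it proves opposite.

**Step 1**
Reactants: 1 methyl 3-oxocyclobutane-1-carboxylate
Product: 2 methyl cis-3-ethynyl-3-hydroxycyclobutane-1-carboxylate (hydroxyl cis to the ester)
Conditions: HC≡CMgBr, THF, −78 °C; H2O
Reagents that add atoms: ethynylmagnesium bromide, C#C[Mg]Br
Why: 1,2-addition of an alkynyl Grignard reagent to the strained ketone, faster than attack on the ester; the nucleophile should enter the puckered ring anti to the C3 ester, so the hydroxyl ends cis to it (one achiral diastereomer, purified at this stage).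

**Step 2**
Reactants: 2 methyl cis-3-ethynyl-3-hydroxycyclobutane-1-carboxylate
Product: 4 methyl cis-3-hydroxy-3-(propa-1,2-dien-1-yl)cyclobutane-1-carboxylate, via propargylic amine 3 (not isolated)
Conditions: (CH2O)n, CuI, Cy2NH, 1,4-dioxane, reflux
Reagents that add atoms: formaldehyde (as paraformaldehyde), C=O
Why: Crabbé allene homologation: copper-mediated Mannich coupling of the terminal alkyne with formaldehyde and the secondary amine gives the propargylic amine, which transfers hydride and loses the imine to leave the terminal allene; the ring stereochemistry is untouched.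

**Step 3**
Reactants: 4 methyl cis-3-hydroxy-3-(propa-1,2-dien-1-yl)cyclobutane-1-carboxylate
Product: 5 methyl (1S)-3-methyl-5-oxocyclohex-3-ene-1-carboxylate
Conditions: [Rh(OH)(cod)]2 (2.5 mol %), DTBM-SEGPHOS (6 mol %, the enantiomer that furnishes (1S)-5), toluene, 80 °C
Reagents that add atoms: none
Why: Ligand exchange gives the monovalent rhodium alkoxide of 4; β-carbon elimination cleaves one of the two enantiotopic carbinol–CH2 bonds of the strained four-membered ring (the C4a–C7 bond) to a primary σ-alkylrhodium tethered to an allenyl ketone, which closes ring A by intramolecular 1,4-carborhodation at the central allene carbon (new C7–C8 bond), and protonation of the rhodium dienolate at the former allene terminus by the next molecule of 4 gives the β-methyl enone and returns the alkoxide. The closest known reaction type is the rhodium-catalysed enantioselective C–C activation of 1-allenyl tert-cyclobutanols to cyclohexenones, here applied to a 3-monosubstituted ring. Ring A closes as a six-membered ring in a carbometalation that is 6-exo with respect to the terminal C=CH2 bond of the allene, the two inserted ring carbons C8a and C8 and the C8 methyl all coming from the allene. The only stereocentre formed, C6, is fixed by the chiral bisphosphine on rhodium, which decides which ring bond breaks; it is made on purpose as the (S) 6-epimer of the target so that it can steer step 6. The step needs enantiotopic-bond selection and ring closure faster than β-hydride elimination of the alkylrhodium (one β-hydrogen, on the ester-bearing carbon); the single cis diastereomer of 4 secures the first (the trans isomer would be expected to give the antipode) and the fast six-membered addition to the electrophilic allenone is relied on for the second.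

**Step 4**
Reactants: 6 (2S)-but-3-yn-2-ol
Product: 7 (2S)-but-3-yn-2-yl methanesulfonate
Conditions: MsCl, Et3N, CH2Cl2, 0 °C
Reagents that add atoms: methanesulfonyl chloride, CS(=O)(=O)Cl
Why: Sulfonylation of the secondary alcohol at oxygen, which leaves the stereocentre unchanged.

**Step 5**
Reactants: 7 (2S)-but-3-yn-2-yl methanesulfonate; 8 methyl cyanoacetate
Product: 9 methyl (3S)-2-cyano-3-methylpent-4-ynoate (both C2 epimers)
Conditions: NaH, THF–DMF, 0 to 40 °C (8 in excess)
Reagents that add atoms: none
Why: SN2 alkylation of sodium cyanoacetate at the secondary propargylic carbon with inversion, which turns the (S) sulfonate into the (3S) carbon-linked centre (the future C2; the descriptor is kept because the priorities change), direct substitution being expected over SN2′ attack for this soft nucleophile.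

**Step 6**
Reactants: 5 methyl (1S)-3-methyl-5-oxocyclohex-3-ene-1-carboxylate; 9 methyl (3S)-2-cyano-3-methylpent-4-ynoate
Product: 11 methyl (1S,5S)-5-[(3S)-4-cyano-5-methoxy-3-methyl-5-oxopent-1-yn-1-yl]-3-methyl-5-(triethylsilyloxy)cyclohex-3-ene-1-carboxylate, via tertiary propargylic alcohol 10 (not isolated)
Conditions: 9, LiN(i-Pr)2 (2 equiv), THF, −78 °C; CeCl3; 5; then Et3SiOTf, −78 to 0 °C
Reagents that add atoms: triethylsilyl trifluoromethanesulfonate, CC[Si](CC)(CC)OS(=O)(=O)C(F)(F)F
Why: Organocerium acetylide 1,2-addition to an enone followed by silylation: two equivalents of amide base mask the acidic cyano ester as its enolate and form the acetylide, which should attack the half-chair enone axially on the face anti to the pseudo-equatorial C6 ester (1,3-induction) and so set C4a with the carbon chain trans to the ester, and trapping the alkoxide as the silyl ether prevents lactonisation onto the cis ester.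

**Step 7**
Reactants: 11 (the alkyne of step 6)
Product: 12 methyl (1S,5R)-5-[(1Z,3R)-4-cyano-5-methoxy-3-methyl-5-oxopent-1-en-1-yl]-3-methyl-5-(triethylsilyloxy)cyclohex-3-ene-1-carboxylate
Conditions: H2 (1 atm), Pd/CaCO3/Pb(OAc)2 (Lindlar catalyst), quinoline, EtOAc, 25 °C
Reagents that add atoms: none
Why: Lindlar semihydrogenation of the internal alkyne by syn addition of hydrogen gives the (Z)-alkene that brings C1 within reach of C8a; the trisubstituted ring alkene and the nitrile should not be touched (descriptors change by priority only).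

**Step 8**
Reactants: 12 (the Z-alkene of step 7)
Product: 13 methyl (1S,5R)-5-[(1Z,3R)-4-bromo-4-cyano-5-methoxy-3-methyl-5-oxopent-1-en-1-yl]-3-methyl-5-(triethylsilyloxy)cyclohex-3-ene-1-carboxylate (both epimers at the brominated carbon)
Conditions: DBU, BrCCl3, CH2Cl2, 0 °C
Reagents that add atoms: bromotrichloromethane, BrC(Cl)(Cl)Cl
Why: Electrophilic bromination of the doubly activated methine through its DBU enolate installs the radical precursor; the new centre is a mixture and is destroyed in the next step.

**Step 9**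
Reactants: 13 (the bromide of step 8)
Product: 14 dimethyl (2R,4aR,6S,8S,8aR)-1-cyano-2,8-dimethyl-4a-(triethylsilyloxy)-1,2,4a,5,6,7,8,8a-octahydronaphthalene-1,6-dicarboxylate (both C1 epimers)
Conditions: Bu3SnH (slow addition), AIBN, benzene, 80 °C
Reagents that add atoms: none
Why: Bu3SnH-mediated radical cyclisation: bromine abstraction gives the electrophilic α-cyano ester radical at C1, which closes ring B 6-exo-trig onto the less substituted carbon C8a of the electron-rich trisubstituted alkene; the short (Z)-alkenyl tether can bridge C4a and C8a on one face only, which makes the ring fusion cis (C8a–H syn to the silyloxy group), and the tertiary C8 radical should take hydrogen from the stannane anti to the new C8a–C1 bond, placing the C8 methyl cis to C1.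

**Step 10**
Reactants: 14 (the bicyclic cyano diester of step 9)
Product: 15 methyl (2R,4aR,6S,8S,8aR)-1-cyano-2,8-dimethyl-4a-(triethylsilyloxy)-1,2,4a,5,6,7,8,8a-octahydronaphthalene-6-carboxylate (both C1 epimers)
Conditions: LiCl, H2O, DMSO, 140 °C
Reagents that add atoms: none
Why: Krapcho dealkoxycarbonylation: chloride demethylates the α-cyano ester, the carboxylate loses CO2 and the nitrile-stabilised carbanion is protonated, leaving C1 as a mixture that is settled in step 12; the unactivated C6 ester reacts far more slowly.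

**Step 11**
Reactants: 15 (the 6S nitrile ester of step 10)
Product: 17 (2R,4aR,6R,8S,8aR)-1-cyano-2,8-dimethyl-4a-(triethylsilyloxy)-1,2,4a,5,6,7,8,8a-octahydronaphthalene-6-carboxylic acid (both C1 epimers), via 6R nitrile ester 16 (not isolated)
Conditions: NaOMe (cat.), MeOH, 60 °C; then aq. NaOH, 25 °C; aq. NaHSO4
Reagents that add atoms: sodium hydroxide, [Na+].[OH-]
Why: Base-mediated epimerisation then saponification: in the cis-decalin the C6 ester of 15 is axial and syn to the axial silyloxy group at C4a, so reversible enolisation by methoxide should move it to the equatorial (6R) position, trans to the oxygen (no lactone possible), after which hydroxide cleaves the only ester left.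

**Step 12**
Reactants: 17 (the nitrile acid of step 11)
Product: 19 (1S,2R,4aR,6R,8S,8aR)-1-formyl-2,8-dimethyl-4a-(triethylsilyloxy)-1,2,4a,5,6,7,8,8a-octahydronaphthalene-6-carboxylic acid, via C1-epimeric aldehyde mixture 18 (not isolated)
Conditions: i-Bu2AlH, CH2Cl2, −78 to −40 °C; aq. potassium sodium tartrate; then DBU, CH2Cl2, 25 °C
Reagents that add atoms: water, O
Why: Hydride reduction of the nitrile by i-Bu2AlH to the N-aluminoimine (the acid is first converted into its unreactive aluminium carboxylate) and hydrolysis give the aldehyde, and DBU-mediated enolisation then equilibrates C1 to the (1S) epimer in which the formyl group is equatorial and trans to both the C2 methyl and C8.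

**Step 13**
Reactants: 20 (2E)-oct-2-en-1-ol
Product: 21 methyl (2E)-oct-2-en-1-yl carbonate
Conditions: ClCO2Me, pyridine, CH2Cl2, 0 °C
Reagents that add atoms: methyl chloroformate, COC(=O)Cl
Why: Acylation of the primary allylic alcohol with a chloroformate gives the carbonate leaving group for the allylic substitution without moving the (E)-alkene.

**Step 14**
Reactants: 21 methyl (2E)-oct-2-en-1-yl carbonate; 22 dimethyl propanedioate
Product: 23 dimethyl 2-[(3S)-oct-1-en-3-yl]propanedioate
Conditions: [Ir(cod)Cl]2 (2 mol %), (R,R,R)-BINOL bis(1-phenylethyl)phosphoramidite (4 mol %), TBD (cat.), THF, 25 °C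
Reagents that add atoms: none
Why: Iridium-catalysed asymmetric allylic alkylation: the phosphoramidite-ligated allyliridium intermediate is attacked by malonate at its substituted terminus, which gives the branched product with a terminal vinyl group, and the chiral ligand sets the (S) centre.

**Step 15**
Reactants: 23 dimethyl 2-[(3S)-oct-1-en-3-yl]propanedioate
Product: 25 methyl 3-[(3S)-oct-1-en-3-yl]-2,5-dioxopyrrolidine-3-carboxylate (both C3 epimers), via acyclic amide 24 (not isolated)
Conditions: NaH, DMF, 0 °C; BrCH2CONH2, 25 °C; then NaOMe (cat.), MeOH, 50 °C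
Reagents that add atoms: 2-bromoacetamide, NC(=O)CBr
Why: C-alkylation of the malonate enolate with the α-haloamide followed by base-catalysed attack of the amide nitrogen on one ester (imide formation); the octenyl stereocentre is not acidic and is untouched.

**Step 16**
Reactants: 25 (the imide ester of step 15)
Product: 26 3-[(3S)-oct-1-en-3-yl]pyrrolidine-2,5-dione (both C3 epimers)
Conditions: LiCl, H2O, DMSO, 140 °C
Reagents that add atoms: none
Why: Krapcho dealkoxycarbonylation of the imide-activated ester leaves the 3-substituted succinimide; the ring centre is a mixture and becomes sp2 in step 19.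

**Step 17**
Reactants: 19 (the aldehyde acid of step 12); 26 3-[(3S)-oct-1-en-3-yl]pyrrolidine-2,5-dione
Product: 27 (1S,2R,4aR,6R,8S,8aR)-1-{hydroxy[4-((3S)-oct-1-en-3-yl)-2,5-dioxopyrrolidin-3-yl]methyl}-2,8-dimethyl-4a-(triethylsilyloxy)-1,2,4a,5,6,7,8,8a-octahydronaphthalene-6-carboxylic acid (mixture at the three new centres)
Conditions: 26 (3 equiv), LiN(i-Pr)2 (6 equiv), THF, −78 °C; then 19; AcOH
Reagents that add atoms: none
Why: Aldol addition: the imide dianion (lithiated at nitrogen, then at the less hindered ring CH2) adds to the aldehyde carbonyl while excess base holds the acid as its carboxylate; the three new centres need no control because all are removed in steps 18 and 19.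

**Step 18**
Reactants: 27 (the aldol adduct of step 17)
Product: 28 (1S,2R,4aR,6R,8S,8aR)-2,8-dimethyl-1-{[4-((3S)-oct-1-en-3-yl)-2,5-dioxopyrrolidin-3-yl]carbonyl}-4a-(triethylsilyloxy)-1,2,4a,5,6,7,8,8a-octahydronaphthalene-6-carboxylic acid (imide ring epimers and enol form)
Conditions: Dess–Martin periodinane, CH2Cl2, 25 °C
Reagents that add atoms: none
Why: Dess–Martin oxidation of the secondary alcohol to the ketone under near-neutral conditions gives the enolisable 3-acylsuccinimide without touching the alkenes, the acid or the silyl ether.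

**Step 19**
Reactants: 28 (the 3-acylsuccinimide of step 18)
Product: 31 (1S,2R,4aR,6R,8S,8aR)-2,8-dimethyl-1-({4-[(3S)-oct-1-en-3-yl]-2,5-dioxo-2,5-dihydro-1H-pyrrol-3-yl}carbonyl)-4a-(triethylsilyloxy)-1,2,4a,5,6,7,8,8a-octahydronaphthalene-6-carboxylic acid, via selenide 29 (not isolated), via selenoxide 30 (not isolated)
Conditions: PhSeCl, pyridine, CH2Cl2, 0 °C; then 30 % H2O2, 0 to 25 °C
Reagents that add atoms: none
Why: α-Selenenylation of the 1,3-dicarbonyl carbon (anti to the neighbouring octenyl-bearing carbon) and oxidation give a selenoxide whose only β-hydrogen is the ring C–H, so selenoxide syn-elimination can only form the endocyclic maleimide double bond, under conditions mild enough not to deprotonate the allylic octenyl centre.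

**Step 20**
Reactants: 31 (the silyl-protected acylmaleimide of step 19)
Product: 32 (1S,2R,4aR,6R,8S,8aR)-4a-hydroxy-2,8-dimethyl-1-({4-[(3S)-oct-1-en-3-yl]-2,5-dioxo-2,5-dihydro-1H-pyrrol-3-yl}carbonyl)-1,2,4a,5,6,7,8,8a-octahydronaphthalene-6-carboxylic acid
Conditions: HF·pyridine, pyridine, THF, 0 to 25 °C
Reagents that add atoms: none
Why: Fluoride-mediated cleavage of the tertiary triethylsilyl ether with buffered HF·pyridine, acidic and not basic, so that the base-labile centre next to the maleimide and the imide ring are not put at risk.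

**Compound list**

1 | methyl 3-oxocyclobutane-1-carboxylate | COC(=O)C1CC(=O)C1 | starting material
2 | methyl cis-3-ethynyl-3-hydroxycyclobutane-1-carboxylate | COC(=O)[C@H]1C[C@](O)(C#C)C1 | intermediate
3 | methyl cis-3-[3-(dicyclohexylamino)prop-1-yn-1-yl]-3-hydroxycyclobutane-1-carboxylate | COC(=O)[C@H]1C[C@](O)(C#CCN(C2CCCCC2)C2CCCCC2)C1 | intermediate (not isolated)
4 | methyl cis-3-hydroxy-3-(propa-1,2-dien-1-yl)cyclobutane-1-carboxylate | COC(=O)[C@H]1C[C@](O)(C=C=C)C1 | intermediate
5 | methyl (1S)-3-methyl-5-oxocyclohex-3-ene-1-carboxylate | O=C1C=C(C)C[C@H](C(=O)OC)C1 | intermediate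
6 | (2S)-but-3-yn-2-ol | C#C[C@H](C)O | starting material
7 | (2S)-but-3-yn-2-yl methanesulfonate | C#C[C@H](C)OS(C)(=O)=O | intermediate
8 | methyl cyanoacetate | N#CCC(=O)OC | starting material
9 | methyl (3S)-2-cyano-3-methylpent-4-ynoate | C#C[C@@H](C)C(C#N)C(=O)OC | intermediate
10 | methyl (1S,5S)-5-[(3S)-4-cyano-5-methoxy-3-methyl-5-oxopent-1-yn-1-yl]-5-hydroxy-3-methylcyclohex-3-ene-1-carboxylate | N#CC(C(=O)OC)[C@H](C)C#C[C@]1(O)C[C@@H](C(=O)OC)CC(C)=C1 | intermediate (not isolated)
11 | methyl (1S,5S)-5-[(3S)-4-cyano-5-methoxy-3-methyl-5-oxopent-1-yn-1-yl]-3-methyl-5-(triethylsilyloxy)cyclohex-3-ene-1-carboxylate | N#CC(C(=O)OC)[C@H](C)C#C[C@]1(O[Si](CC)(CC)CC)C[C@@H](C(=O)OC)CC(C)=C1 | intermediate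
12 | methyl (1S,5R)-5-[(1Z,3R)-4-cyano-5-methoxy-3-methyl-5-oxopent-1-en-1-yl]-3-methyl-5-(triethylsilyloxy)cyclohex-3-ene-1-carboxylate | N#CC(C(=O)OC)[C@H](C)/C=C\[C@]1(O[Si](CC)(CC)CC)C[C@@H](C(=O)OC)CC(C)=C1 | intermediate
13 | methyl (1S,5R)-5-[(1Z,3R)-4-bromo-4-cyano-5-methoxy-3-methyl-5-oxopent-1-en-1-yl]-3-methyl-5-(triethylsilyloxy)cyclohex-3-ene-1-carboxylate | N#CC(Br)(C(=O)OC)[C@H](C)/C=C\[C@]1(O[Si](CC)(CC)CC)C[C@@H](C(=O)OC)CC(C)=C1 | intermediate
14 | dimethyl (2R,4aR,6S,8S,8aR)-1-cyano-2,8-dimethyl-4a-(triethylsilyloxy)-1,2,4a,5,6,7,8,8a-octahydronaphthalene-1,6-dicarboxylate | N#CC1(C(=O)OC)[C@H]2[C@@H](C)C[C@H](C(=O)OC)C[C@@]2(O[Si](CC)(CC)CC)C=C[C@H]1C | intermediate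
15 | methyl (2R,4aR,6S,8S,8aR)-1-cyano-2,8-dimethyl-4a-(triethylsilyloxy)-1,2,4a,5,6,7,8,8a-octahydronaphthalene-6-carboxylate | N#CC1[C@H]2[C@@H](C)C[C@H](C(=O)OC)C[C@@]2(O[Si](CC)(CC)CC)C=C[C@H]1C | intermediate
16 | methyl (2R,4aR,6R,8S,8aR)-1-cyano-2,8-dimethyl-4a-(triethylsilyloxy)-1,2,4a,5,6,7,8,8a-octahydronaphthalene-6-carboxylate | N#CC1[C@H]2[C@@H](C)C[C@@H](C(=O)OC)C[C@@]2(O[Si](CC)(CC)CC)C=C[C@H]1C | intermediate (not isolated)
17 | (2R,4aR,6R,8S,8aR)-1-cyano-2,8-dimethyl-4a-(triethylsilyloxy)-1,2,4a,5,6,7,8,8a-octahydronaphthalene-6-carboxylic acid | N#CC1[C@H]2[C@@H](C)C[C@@H](C(=O)O)C[C@@]2(O[Si](CC)(CC)CC)C=C[C@H]1C | intermediate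
18 | (2R,4aR,6R,8S,8aR)-1-formyl-2,8-dimethyl-4a-(triethylsilyloxy)-1,2,4a,5,6,7,8,8a-octahydronaphthalene-6-carboxylic acid, C1 epimer mixture | O=CC1[C@H]2[C@@H](C)C[C@@H](C(=O)O)C[C@@]2(O[Si](CC)(CC)CC)C=C[C@H]1C | intermediate (not isolated)
19 | (1S,2R,4aR,6R,8S,8aR)-1-formyl-2,8-dimethyl-4a-(triethylsilyloxy)-1,2,4a,5,6,7,8,8a-octahydronaphthalene-6-carboxylic acid | O=C[C@@H]1[C@H]2[C@@H](C)C[C@@H](C(=O)O)C[C@@]2(O[Si](CC)(CC)CC)C=C[C@H]1C | intermediate
20 | (2E)-oct-2-en-1-ol | CCCCC/C=C/CO | starting material
21 | methyl (2E)-oct-2-en-1-yl carbonate | CCCCC/C=C/COC(=O)OC | intermediate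
22 | dimethyl propanedioate | COC(=O)CC(=O)OC | starting material
23 | dimethyl 2-[(3S)-oct-1-en-3-yl]propanedioate | C=C[C@H](CCCCC)C(C(=O)OC)C(=O)OC | intermediate
24 | dimethyl 2-(2-amino-2-oxoethyl)-2-[(3S)-oct-1-en-3-yl]propanedioate | C=C[C@H](CCCCC)C(CC(N)=O)(C(=O)OC)C(=O)OC | intermediate (not isolated)
25 | methyl 3-[(3S)-oct-1-en-3-yl]-2,5-dioxopyrrolidine-3-carboxylate | C=C[C@H](CCCCC)C1(C(=O)OC)CC(=O)NC1=O | intermediate
26 | 3-[(3S)-oct-1-en-3-yl]pyrrolidine-2,5-dione | C=C[C@H](CCCCC)C1CC(=O)NC1=O | intermediate
27 | (1S,2R,4aR,6R,8S,8aR)-1-{hydroxy[4-((3S)-oct-1-en-3-yl)-2,5-dioxopyrrolidin-3-yl]methyl}-2,8-dimethyl-4a-(triethylsilyloxy)-1,2,4a,5,6,7,8,8a-octahydronaphthalene-6-carboxylic acid | C=C[C@H](CCCCC)C1C(C(O)[C@@H]2[C@H]3[C@@H](C)C[C@@H](C(=O)O)C[C@@]3(O[Si](CC)(CC)CC)C=C[C@H]2C)C(=O)NC1=O | intermediate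
28 | (1S,2R,4aR,6R,8S,8aR)-2,8-dimethyl-1-{[4-((3S)-oct-1-en-3-yl)-2,5-dioxopyrrolidin-3-yl]carbonyl}-4a-(triethylsilyloxy)-1,2,4a,5,6,7,8,8a-octahydronaphthalene-6-carboxylic acid | C=C[C@H](CCCCC)C1C(C(=O)[C@@H]2[C@H]3[C@@H](C)C[C@@H](C(=O)O)C[C@@]3(O[Si](CC)(CC)CC)C=C[C@H]2C)C(=O)NC1=O | intermediate
29 | the 3-(phenylselanyl) derivative of 28 (selenium on the acyl-bearing ring carbon) | C=C[C@H](CCCCC)C1C([Se]c2ccccc2)(C(=O)[C@@H]3[C@H]4[C@@H](C)C[C@@H](C(=O)O)C[C@@]4(O[Si](CC)(CC)CC)C=C[C@H]3C)C(=O)NC1=O | intermediate (not isolated)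
30 | the selenoxide of 29 | C=C[C@H](CCCCC)C1C([Se](=O)c2ccccc2)(C(=O)[C@@H]3[C@H]4[C@@H](C)C[C@@H](C(=O)O)C[C@@]4(O[Si](CC)(CC)CC)C=C[C@H]3C)C(=O)NC1=O | intermediate (not isolated)
31 | (1S,2R,4aR,6R,8S,8aR)-2,8-dimethyl-1-({4-[(3S)-oct-1-en-3-yl]-2,5-dioxo-2,5-dihydro-1H-pyrrol-3-yl}carbonyl)-4a-(triethylsilyloxy)-1,2,4a,5,6,7,8,8a-octahydronaphthalene-6-carboxylic acid | C=C[C@H](CCCCC)C1=C(C(=O)[C@@H]2[C@H]3[C@@H](C)C[C@@H](C(=O)O)C[C@@]3(O[Si](CC)(CC)CC)C=C[C@H]2C)C(=O)NC1=O | intermediate
32 | (1S,2R,4aR,6R,8S,8aR)-4a-hydroxy-2,8-dimethyl-1-({4-[(3S)-oct-1-en-3-yl]-2,5-dioxo-2,5-dihydro-1H-pyrrol-3-yl}carbonyl)-1,2,4a,5,6,7,8,8a-octahydronaphthalene-6-carboxylic acid | C=C[C@H](CCCCC)C1=C(C(=O)[C@@H]2[C@H]3[C@@H](C)C[C@@H](C(=O)O)C[C@@]3(O)C=C[C@H]2C)C(=O)NC1=O | target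

**Count and risks**

Total steps: 20. Longest linear sequence: 14 steps (steps 1–3, 6–12, 17–20).

Steps most likely to fail:

1. Step 3. The σ-alkylrhodium intermediate may undergo β-hydride elimination (its β-hydrogen sits on the ester-bearing carbon) before it closes the ring, or the catalyst may discriminate the two ring bonds poorly. The fallback sets out from compound 22 and comes back at compound 5; it gives up the ring expansion and closes ring A directly. 22 is alkylated twice with chloroacetone (K2CO3, NaI, acetone) to dimethyl 2,2-bis(2-oxopropyl)propanedioate F1. Demethoxycarbonylation (LiCl, wet DMSO, 150 °C) gives the symmetric diketo ester methyl 4-oxo-2-(2-oxopropyl)pentanoate F2. A cinchona-derived primary amine salt (9-amino-9-deoxy-epi-quinine, acid co-catalyst, toluene) then effects a desymmetrising enamine aldol condensation between the two enantiotopic acetonyl arms and should give 5 (the pseudoenantiomeric amine is used if the sense is opposite).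

2. Step 9. The C1 radical may be reduced by the stannane before the slow 6-exo closure onto the hindered alkene carbon, or the hydrogen transfer to C8 may show poor facial selectivity. The fallback sets out from compound 12 and comes back at compound 14. Oxidative free-radical cyclisation of the unbrominated cyano ester with Mn(OAc)3 and Cu(OAc)2 (AcOH–MeCN, 25 °C) generates the same C1 radical from the manganese enolate with no competing hydrogen donor. The cyclised tertiary radical is oxidised by the copper salt to the 8-methylidene bicycle F3 (ring configuration as in 14). Hydrogen-atom-transfer hydrogenation (Mn(dpm)3, PhSiH3, t-BuOOH, i-PrOH), selective for the 1,1-disubstituted alkene over the cis-disubstituted alkene of ring B, then reduces F3 to 14 with a small hydrogen donor.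

3. Step 17. The basic dianion may enolise the hindered α-branched aldehyde in place of adding to it, the adduct may undergo retro-aldol on work-up, or the imide acyl group may transfer to the new alkoxide. The fallback sets out from compound 26 and comes back at compound 28. 26 is selenenylated at the ring CH2 (LiN(i-Pr)2 2 equiv, PhSeBr, −78 °C) to 3-[(3S)-oct-1-en-3-yl]-4-(phenylselanyl)pyrrolidine-2,5-dione F4. Oxidation with H2O2 gives the selenoxide F5, which eliminates to the maleimide 3-[(3S)-oct-1-en-3-yl]-1H-pyrrole-2,5-dione F6. A thiazolium-catalysed Stetter reaction of aldehyde 19 with F6 (3-benzyl-5-(2-hydroxyethyl)-4-methylthiazolium chloride, Et3N, EtOH, 60 °C) adds the acyl anion equivalent to the unsubstituted maleimide carbon and should give 28 in one operation. Only a weak amine base and a short reaction time are used, because F6 can isomerise by γ-deprotonation.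

**Further compounds**

F1 | step 3 | dimethyl 2,2-bis(2-oxopropyl)propanedioate | COC(=O)C(CC(C)=O)(CC(C)=O)C(=O)OC
F2 | step 3 | methyl 4-oxo-2-(2-oxopropyl)pentanoate | COC(=O)C(CC(C)=O)CC(C)=O
F3 | step 9 | dimethyl 1-cyano-2-methyl-8-methylidene-4a-(triethylsilyloxy)-1,2,4a,5,6,7,8,8a-octahydronaphthalene-1,6-dicarboxylate, ring configuration as in 14 | N#CC1(C(=O)OC)[C@H]2C(=C)C[C@H](C(=O)OC)C[C@@]2(O[Si](CC)(CC)CC)C=C[C@H]1C
F4 | step 17 | 3-[(3S)-oct-1-en-3-yl]-4-(phenylselanyl)pyrrolidine-2,5-dione | C=C[C@H](CCCCC)C1C([Se]c2ccccc2)C(=O)NC1=O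
F5 | step 17 | 3-[(3S)-oct-1-en-3-yl]-4-(phenylseleninyl)pyrrolidine-2,5-dione | C=C[C@H](CCCCC)C1C([Se](=O)c2ccccc2)C(=O)NC1=O
F6 | step 17 | 3-[(3S)-oct-1-en-3-yl]-1H-pyrrole-2,5-dione | C=C[C@H](CCCCC)C1=CC(=O)NC1=O
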